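In a one-step world, substrate to ring, the percent of ring follows the clock and ignores the charge. Here are the flask, the earlier runs and the questions:

| flask | substrate | remark | time |
|---|---|---|---|
| north-east | 13 mM | run made earlier |  |
| south-east | 52 mM | run made earlier |  |
| flask | 26 mM |  | 4.0 d |

| run | time / d | open dimer / % | ring / % |
|---|---|---|---|
| north-east | 0.0625 | 13.9 | 14.8 |
| north-east | 0.208 | 23.1 | 35.3 |
| north-east | 0.833 | 25.7 | 59.8 |
| north-east | 2.50 | 25.6 | 63.3 |
| south-east | 0.0625 | 33.6 | 13.1 |
| south-east | 0.208 | 38.4 | 23.3 |
| south-east | 0.833 | 33.0 | 31.0 |
| south-east | 2.50 | 32.7 | 30.6 |

(each reading ± 0.5 percentage points)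

- percent here means substrate units held: one open dimer counts as two
- percent here means substrate units held: one open trimer counts as three
- steps under discussion: substrate -> ring; 2 substrate -> open dimer; substrate + open dimer -> open trimer

1. time, not beyond 4.0 d, at which the flask holds most open dimer
2. the amount of open dimer, in percent of the substrate charged, at that time
3. the first time at which open dimer reaches 17%, in the same percent

The runs begin close to that world: at 0.0625 d ring reads 14.8% in the north-east run and 13.1% in the south-east run. Yet their last readings are 63.3% and 30.6%, about half. How can so close a start end so differently?

The steps to open dimer and open trimer each need two partners, so as written their pull on a substrate grows with concentration, while the ring step's does not. Ask, then, about the end state. South-east ring moves by less than the scatter between its last two readings. North-east ring still rises by 3.5 percentage points between its last two readings, less than the 24 points between the two before, so I take last readings as ends, the north-east one as my assumption. The odds against ring, everything else over ring, are 0.580 north-east and 2.27 south-east, a factor 3.91 for a charge factor 4.00. Dividing charge by odds and averaging the runs gives 22.7 mM. Call this H, the half-ring charge, the charge at which ring ends at even odds; it resembles an effective molarity.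

odds against ring = c(substrate, charged) / H

ring at the end = 1 / (1 + odds)

For the flask, I reckon odds of 1.15, so ring ends at 46.6%.

The forecast, “Using ring formed as the clock”, gave a peak of 33% at 0.27 d and 17% after 0.88 h.

The flask peaks at 33.2% of open dimer at 0.275 d, reaches 17% after 0.879 h, and holds 46.8% ring at 4.00 d, against the 46.6% from H.

    substrate → ring (k = 0.120 h⁻¹)
    2 substrate → open dimer (k = 5.40 M⁻¹ h⁻¹)
    substrate + open dimer → open trimer (k = 5.80 M⁻¹ h⁻¹)

The neighbour charged with 100 mM takes the same reckoning: odds of 4.41, so ring at 18.5%. That neighbour ends with more ring than the reckoning gives, 19.6%, beside 33.6% open dimer and 46.9% open trimer.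

The numbers in the tables are simulated with constants of no real substance.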